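**Strategy.** Everything rests on disconnecting the pyran ring at C4–C4a (isochromene numbering) while the carbocycle is still a benzene ring. The key step is a 6-endo Mizoroki–Heck cyclisation: the aryl triflate carbon C4a adds to C4, the free terminus of the 2-oxy-1,3-diene C4=C3(O2)–CH=CH–CO2tBu that hangs on O2 of a benzyl ether. It exploits this dienoate: carbopalladation at C4 gives an allylpalladium over C3–Cα–Cβ, and β-hydride elimination returns the C3=C4 enol ether, so ring, enol ether and acrylate arise together. Later the phenol is oxidised to the C8a=C1 quinone methide, C7=C8 is dihydroxylated and C8-OH acylated.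

Key step: step 6

Assumption: 2,4-dihydroxy-5-methylbenzaldehyde (1) is taken as purchasable (otherwise one Vilsmeier formylation of 4-methylresorcinol gives it); atom numbers follow the isochromene skeleton, and Cα, Cβ are the two CH carbons of the acrylate.

**Step 1**
Reactants: 1 2,4-dihydroxy-5-methylbenzaldehyde
Product: 2 2-hydroxy-5-methyl-4-[(triisopropylsilyl)oxy]benzaldehyde
Conditions: TIPSCl, imidazole, DMF, 0 °C to rt
Reagents that add atoms: chlorotriisopropylsilane (TIPSCl), CC(C)[Si](Cl)(C(C)C)C(C)C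
Why: Silyl ether formation should be selective for the 4-OH, because the 2-OH is tied up in a hydrogen bond to the aldehyde.

**Step 2**
Reactants: 2 2-hydroxy-5-methyl-4-[(triisopropylsilyl)oxy]benzaldehyde
Product: 3 2-formyl-4-methyl-5-[(triisopropylsilyl)oxy]phenyl trifluoromethanesulfonate
Conditions: Tf2O, pyridine, CH2Cl2, 0 °C
Reagents that add atoms: trifluoromethanesulfonic anhydride (Tf2O), FC(F)(F)S(=O)(=O)OS(=O)(=O)C(F)(F)F
Why: O-Sulfonylation of the remaining phenol (aryl triflate formation) turns C4a into a cross-coupling electrophile.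

**Step 3**
Reactants: 3 2-formyl-4-methyl-5-[(triisopropylsilyl)oxy]phenyl trifluoromethanesulfonate
Product: 4 2-(hydroxymethyl)-4-methyl-5-[(triisopropylsilyl)oxy]phenyl trifluoromethanesulfonate
Conditions: NaBH4, THF/MeOH, 0 °C
Reagents that add atoms: none
Why: Chemoselective borohydride reduction of the aldehyde should leave the aryl triflate and the silyl ether untouched.

**Step 4**
Reactants: 4 2-(hydroxymethyl)-4-methyl-5-[(triisopropylsilyl)oxy]phenyl trifluoromethanesulfonate; 5 (E)-4-tert-butoxy-4-oxobut-2-enoic acid (mono-tert-butyl fumarate)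
Product: 6 tert-butyl 5-methyl-4-[(triisopropylsilyl)oxy]-2-(triflyloxy)benzyl (E)-but-2-enedioate
Conditions: EDC·HCl, DMAP (cat.), CH2Cl2, 0 °C to rt
Reagents that add atoms: none
Why: Carbodiimide (Steglich) esterification of the primary benzylic alcohol with the free acid of the fumarate half-ester.

**Step 5**
Reactants: 6 tert-butyl 5-methyl-4-[(triisopropylsilyl)oxy]-2-(triflyloxy)benzyl (E)-but-2-enedioate
Product: 7 tert-butyl (E)-4-({5-methyl-4-[(triisopropylsilyl)oxy]-2-(triflyloxy)benzyl}oxy)penta-2,4-dienoate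
Conditions: Cp2TiMe2, toluene, 70 °C, dark
Reagents that add atoms: dimethyltitanocene (Petasis reagent, Cp2TiMe2), C[Ti](C)(C1C=CC=C1)C1C=CC=C1
Why: Petasis carbonyl methylenation should convert the benzylic ester carbonyl, which is far less hindered than the tert-butyl ester carbonyl, into the 2-alkoxy-1,3-diene.

**Step 6**
Reactants: 7 tert-butyl (E)-4-({5-methyl-4-[(triisopropylsilyl)oxy]-2-(triflyloxy)benzyl}oxy)penta-2,4-dienoate
Product: 8 tert-butyl (E)-3-{7-methyl-6-[(triisopropylsilyl)oxy]-1H-isochromen-3-yl}prop-2-enoate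
Conditions: Pd(OAc)2 (10 mol %), P(o-tol)3, LiCl, Et3N, DMF, 80 °C
Reagents that add atoms: none
Why: Zerovalent palladium inserts into the aryl triflate at C4a and, after chloride exchange to the neutral arylpalladium chloride, adds syn across the diene terminus so that C4a bonds to C4 and palladium sits on C3 as an η3-allyl complex over C3–Cα–Cβ; syn β-hydride elimination of one H4 from the C3 σ-form gives the C3=C4 enol ether, and Et3N returns zerovalent palladium. The closest known reaction type is the intramolecular Mizoroki–Heck reaction of aryl halides and triflates with 1,3-dienes. The pyran ring is closed in the 6-endo-trig mode with respect to the C3=C4 double bond. No stereocenter is formed. The step needs attack at C4 and not the 5-exo attack at C3; this should be secured by the allyl stabilisation that only C4 attack provides, by C3 being fully substituted, and by the neutral chloride pathway, which steers the aryl group to the unsubstituted alkene terminus.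

**Step 7**
Reactants: 8 tert-butyl (E)-3-{7-methyl-6-[(triisopropylsilyl)oxy]-1H-isochromen-3-yl}prop-2-enoate
Product: 9 tert-butyl (E)-3-(6-hydroxy-7-methyl-1H-isochromen-3-yl)prop-2-enoate
Conditions: TBAF, AcOH, THF, 0 °C
Reagents that add atoms: none
Why: Fluoride-mediated desilylation frees the phenol that lies para to C8a.

**Step 8**
Reactants: 9 tert-butyl (E)-3-(6-hydroxy-7-methyl-1H-isochromen-3-yl)prop-2-enoate
Product: 12 tert-butyl (E)-3-[(7R,8R)-7,8-dihydroxy-7-methyl-6-oxo-7,8-dihydro-6H-isochromen-3-yl]prop-2-enoate, via quinone methide 10 (not isolated), via cyclic osmate ester 11 (not isolated)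
Conditions: Ag2O, 4 Å MS, CH2Cl2, rt, filter; then OsO4 (1.05 equiv), (DHQD)2PHAL (1.2 equiv), CH2Cl2/toluene, −78 °C; then aq. NaHSO3
Reagents that add atoms: osmium tetroxide (OsO4), O=[Os](=O)(=O)=O
Why: Silver oxide dehydrogenates the para-(alkoxymethyl)phenol to the C8a=C1 para-quinone methide, and OsO4 then adds across C7=C8 in a Sharpless-type asymmetric syn-dihydroxylation (stoichiometric, ligand-accelerated osmylation): syn addition makes the 7,8-diol cis, the (DHQD)2PHAL ligand is expected from the Sharpless quadrant model (H8 in the hindered quadrant) to send both oxygens to the face that gives 7R,8R, and C7=C8 should react in preference to the other double bonds because only there does the product keep the vinylogous ester conjugation of the pyran ring.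

**Step 9**
Reactants: 13 orsellinic acid (2,4-dihydroxy-6-methylbenzoic acid)
Product: 14 triethylsilyl 2-methyl-4,6-bis[(triethylsilyl)oxy]benzoate
Conditions: TESCl (3.5 equiv), imidazole, DMAP (cat.), DMF, rt
Reagents that add atoms: chlorotriethylsilane (TESCl), CC[Si](Cl)(CC)CC
Why: Exhaustive silylation masks both phenols as silyl ethers and gives a silyl ester that can be converted into the acid chloride under neutral conditions.

**Step 10**
Reactants: 12 tert-butyl (E)-3-[(7R,8R)-7,8-dihydroxy-7-methyl-6-oxo-7,8-dihydro-6H-isochromen-3-yl]prop-2-enoate; 14 triethylsilyl 2-methyl-4,6-bis[(triethylsilyl)oxy]benzoate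
Product: 16 (7R,8R)-3-[(E)-3-tert-butoxy-3-oxoprop-1-enyl]-7-hydroxy-7-methyl-6-oxo-7,8-dihydro-6H-isochromen-8-yl 2-methyl-4,6-bis[(triethylsilyl)oxy]benzoate, via acid chloride 15 (not isolated)
Conditions: 14, (COCl)2, DMF (cat.), CH2Cl2, 0 °C to rt; then 12, Et3N, DMAP, CH2Cl2, 0 °C to rt
Reagents that add atoms: none
Why: Oxalyl chloride/DMF turns the silyl ester into the acid chloride, and DMAP-catalysed acylation (nucleophilic acyl substitution) should take place only at the secondary C8-OH, the tertiary C7-OH being too hindered; the C8–O bond is not broken, so its configuration is retained.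

**Step 11**
Reactants: 16 (7R,8R)-3-[(E)-3-tert-butoxy-3-oxoprop-1-enyl]-7-hydroxy-7-methyl-6-oxo-7,8-dihydro-6H-isochromen-8-yl 2-methyl-4,6-bis[(triethylsilyl)oxy]benzoate
Product: 17 target
Conditions: TFA/CH2Cl2/H2O, 0 °C to rt
Reagents that add atoms: none
Why: Acidolytic global deprotection: TFA should cleave the tert-butyl ester with loss of isobutene and hydrolyse the two aryl triethylsilyl ethers, leaving both stereocenters untouched.

**Compound list**

1 | 2,4-dihydroxy-5-methylbenzaldehyde | Cc1cc(C=O)c(O)cc1O | starting material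
2 | 2-hydroxy-5-methyl-4-[(triisopropylsilyl)oxy]benzaldehyde | Cc1cc(C=O)c(O)cc1O[Si](C(C)C)(C(C)C)C(C)C | intermediate
3 | 2-formyl-4-methyl-5-[(triisopropylsilyl)oxy]phenyl trifluoromethanesulfonate | Cc1cc(C=O)c(OS(=O)(=O)C(F)(F)F)cc1O[Si](C(C)C)(C(C)C)C(C)C | intermediate
4 | 2-(hydroxymethyl)-4-methyl-5-[(triisopropylsilyl)oxy]phenyl trifluoromethanesulfonate | Cc1cc(CO)c(OS(=O)(=O)C(F)(F)F)cc1O[Si](C(C)C)(C(C)C)C(C)C | intermediate
5 | (E)-4-tert-butoxy-4-oxobut-2-enoic acid (mono-tert-butyl fumarate) | OC(=O)/C=C/C(=O)OC(C)(C)C | starting material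
6 | tert-butyl 5-methyl-4-[(triisopropylsilyl)oxy]-2-(triflyloxy)benzyl (E)-but-2-enedioate | Cc1cc(COC(=O)/C=C/C(=O)OC(C)(C)C)c(OS(=O)(=O)C(F)(F)F)cc1O[Si](C(C)C)(C(C)C)C(C)C | intermediate
7 | tert-butyl (E)-4-({5-methyl-4-[(triisopropylsilyl)oxy]-2-(triflyloxy)benzyl}oxy)penta-2,4-dienoate | Cc1cc(COC(=C)/C=C/C(=O)OC(C)(C)C)c(OS(=O)(=O)C(F)(F)F)cc1O[Si](C(C)C)(C(C)C)C(C)C | intermediate
8 | tert-butyl (E)-3-{7-methyl-6-[(triisopropylsilyl)oxy]-1H-isochromen-3-yl}prop-2-enoate | Cc1cc2c(cc1O[Si](C(C)C)(C(C)C)C(C)C)C=C(/C=C/C(=O)OC(C)(C)C)OC2 | intermediate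
9 | tert-butyl (E)-3-(6-hydroxy-7-methyl-1H-isochromen-3-yl)prop-2-enoate | Cc1cc2c(cc1O)C=C(/C=C/C(=O)OC(C)(C)C)OC2 | intermediate
10 | tert-butyl (E)-3-(7-methyl-6-oxo-6H-isochromen-3-yl)prop-2-enoate (para-quinone methide) | CC1=CC2=COC(/C=C/C(=O)OC(C)(C)C)=CC2=CC1=O | intermediate
11 | cyclic (7R,8R)-7,8-osmate ester of 10 (hexavalent osmium, ligand not drawn) | O=[Os]1(=O)O[C@@H]2C3=COC(/C=C/C(=O)OC(C)(C)C)=CC3=CC(=O)[C@]2(C)O1 | intermediate
12 | tert-butyl (E)-3-[(7R,8R)-7,8-dihydroxy-7-methyl-6-oxo-7,8-dihydro-6H-isochromen-3-yl]prop-2-enoate | O[C@@H]1C2=COC(/C=C/C(=O)OC(C)(C)C)=CC2=CC(=O)[C@]1(C)O | intermediate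
13 | orsellinic acid (2,4-dihydroxy-6-methylbenzoic acid) | Cc1cc(O)cc(O)c1C(=O)O | starting material
14 | triethylsilyl 2-methyl-4,6-bis[(triethylsilyl)oxy]benzoate | Cc1cc(O[Si](CC)(CC)CC)cc(O[Si](CC)(CC)CC)c1C(=O)O[Si](CC)(CC)CC | intermediate
15 | 2-methyl-4,6-bis[(triethylsilyl)oxy]benzoyl chloride | Cc1cc(O[Si](CC)(CC)CC)cc(O[Si](CC)(CC)CC)c1C(=O)Cl | intermediate
16 | (7R,8R)-3-[(E)-3-tert-butoxy-3-oxoprop-1-enyl]-7-hydroxy-7-methyl-6-oxo-7,8-dihydro-6H-isochromen-8-yl 2-methyl-4,6-bis[(triethylsilyl)oxy]benzoate | Cc1cc(O[Si](CC)(CC)CC)cc(O[Si](CC)(CC)CC)c1C(=O)O[C@@H]1C2=COC(/C=C/C(=O)OC(C)(C)C)=CC2=CC(=O)[C@]1(C)O | intermediate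
17 | (7R,8R)-3-[(E)-2-carboxyvinyl]-7-hydroxy-7-methyl-6-oxo-7,8-dihydro-6H-isochromen-8-yl 2,4-dihydroxy-6-methylbenzoate | Cc1cc(O)cc(O)c1C(=O)O[C@@H]1C2=COC(/C=C/C(=O)O)=CC2=CC(=O)[C@]1(C)O | target

**Step count.** Total: 11 steps. Longest linear sequence: 10 steps (steps 1–8, 10 and 11).

**Steps most likely to fail**

Step 8 (oxidation and asymmetric dihydroxylation). What may go wrong: osmylation at the C1=C8a, C3=C4 or C4a=C5 double bonds, poor facial selectivity on the flat quinone methide, or addition of water at C1 before osmylation. The fallback reaches the diol by epoxidation and carbon dioxide insertion instead of osmylation. It sets out from 10, made from 9 with Ag2O as in step 8. Jacobsen–Katsuki epoxidation under anhydrous conditions should give the 7,8-epoxide F1; the reagents are (salen)MnCl (the chloride of trivalent manganese with the N,N'-bis(3,5-di-tert-butylsalicylidene)-trans-1,2-cyclohexanediamine ligand), mCPBA and N-methylmorpholine N-oxide in CH2Cl2 at −78 °C, using the catalyst enantiomer that places the oxygen on the face of the later 7-OH. LiBr-catalysed insertion of CO2 (1 atm, THF, 60 °C) should open F1 at C8 with bromide and close again with a second inversion, giving the cis-fused cyclic carbonate F2. K2CO3 in MeOH at 0 °C then frees the cis-diol, and the route is rejoined at 12.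

Step 6 (Heck cyclisation). What may go wrong: 5-exo carbopalladation at C3 followed by cyclopropanation or ring-opening cascades, or capture of the allylpalladium by a nucleophile before β-hydride elimination. The fallback sets out from 3. Wittig reaction of 3-(trimethylsilyl)propynal with Ph3P=CHCO2tBu gives the silylated enyne ester F3, and K2CO3 in MeOH gives the terminal enyne ester F4. Sonogashira coupling of 3 with F4 (Pd(PPh3)2Cl2, CuI, Et3N, THF) gives the 2-alkynylbenzaldehyde F5, and TBAF/AcOH gives the phenol F6. AgOTf-catalysed 6-endo-dig cycloisomerisation (CH2Cl2, rt) should convert F6 into its isomer, the quinone methide, so the route is rejoined at 10. In this variant the same carbon–carbon bond is made by cross-coupling and the ring is closed at oxygen.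

Step 5 (Petasis methylenation). What may go wrong: competing methylenation of the tert-butyl ester carbonyl, or attack of the titanium carbene on the electron-poor double bond. The fallback installs the ester after the methylenation and sets out from 4. Acylation with acryloyl chloride (Et3N, CH2Cl2, 0 °C) gives the acrylate F7, which has only one carbonyl group. Cp2TiMe2 (toluene, 70 °C) gives the 2-(benzyloxy)buta-1,3-diene F8. Cross-metathesis of its monosubstituted vinyl group with tert-butyl acrylate (second-generation Hoveyda–Grubbs catalyst, (H2IMes)Cl2Ru=CH(C6H4-2-OiPr), CH2Cl2, 40 °C) should give the E-dienoate, and the route is rejoined at 7.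

**Further compounds**

F1 | step 8 | tert-butyl (E)-3-[(7R,8R)-7,8-epoxy-7-methyl-6-oxo-7,8-dihydro-6H-isochromen-3-yl]prop-2-enoate | O1[C@@H]2C3=COC(/C=C/C(=O)OC(C)(C)C)=CC3=CC(=O)[C@]12C
F2 | step 8 | cyclic 7,8-carbonate of tert-butyl (E)-3-[(7R,8R)-7,8-dihydroxy-7-methyl-6-oxo-7,8-dihydro-6H-isochromen-3-yl]prop-2-enoate | O=C1O[C@@H]2C3=COC(/C=C/C(=O)OC(C)(C)C)=CC3=CC(=O)[C@]2(C)O1
F3 | step 6 | tert-butyl (E)-5-(trimethylsilyl)pent-2-en-4-ynoate | C[Si](C)(C)C#C/C=C/C(=O)OC(C)(C)C
F4 | step 6 | tert-butyl (E)-pent-2-en-4-ynoate | C#C/C=C/C(=O)OC(C)(C)C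
F5 | step 6 | tert-butyl (E)-5-{2-formyl-4-methyl-5-[(triisopropylsilyl)oxy]phenyl}pent-2-en-4-ynoate | Cc1cc(C=O)c(C#C/C=C/C(=O)OC(C)(C)C)cc1O[Si](C(C)C)(C(C)C)C(C)C
F6 | step 6 | tert-butyl (E)-5-(2-formyl-5-hydroxy-4-methylphenyl)pent-2-en-4-ynoate | Cc1cc(C=O)c(C#C/C=C/C(=O)OC(C)(C)C)cc1O
F7 | step 5 | 5-methyl-4-[(triisopropylsilyl)oxy]-2-(triflyloxy)benzyl prop-2-enoate | Cc1cc(COC(=O)C=C)c(OS(=O)(=O)C(F)(F)F)cc1O[Si](C(C)C)(C(C)C)C(C)C
F8 | step 5 | 2-[(buta-1,3-dien-2-yloxy)methyl]-4-methyl-5-[(triisopropylsilyl)oxy]phenyl trifluoromethanesulfonate | Cc1cc(COC(=C)C=C)c(OS(=O)(=O)C(F)(F)F)cc1O[Si](C(C)C)(C(C)C)C(C)C
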